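The cyclohexenone ring hides two polarity-matched bonds: C4–C5, the bond of a syn-aldol between two carbinol carbons (trans-diol on the ring), and C1–C6, the acyloin bond between the ketone and the quaternary carbinol. Cutting both divides the 2,3-dihydro target into an oleic-acid-derived hydroxymethyl ketone (C5, C6, chain) and a four-carbon dialdehyde unit (C1–C4). One flask joins them: a primary amino acid makes C4–C5, a triazolylidene then closes C1–C6, giving the ring, two C–C bonds and all three stereocentres. The precursors are (Z)-1-hydroxynonadec-10-en-2-one and butanedial carried as its mono(dimethyl acetal), because free 1,4-dialdehyde would destroy the primary amine by Paal–Knorr pyrrole formation.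

Key step: step 4

Numbering used throughout: C1 carbonyl, C2=C3, C4 and C5 secondary carbinols, C6 quaternary carbinol, C1' first chain carbon.

Stereochemical reading of the target: 4S,5R,6R. C4–OH is trans to C5–OH, and C5–OH is cis to C6–OH. The 2,3-dihydro compound 11 has the same spatial arrangement and reads 2R,3R,4S as a cyclohexanone.

Assumption: the sense of induction of O-tert-butyl-L-threonine is taken from its behaviour with hydroxyacetone (L-series gives the 3R,4S-type syn diol, which maps onto 4S,5R here). The D-enantiomer is equally available should the sense prove opposite.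

Step 1
Reactants: 1 oleic acid ((Z)-octadec-9-enoic acid, high-purity grade)
Product: 2 oleoyl chloride ((Z)-octadec-9-enoyl chloride)
Conditions: (COCl)2 (1.3 equiv), DMF (cat.), CH2Cl2, 0 °C to rt
Reagents that add atoms: oxalyl chloride, O=C(Cl)C(=O)Cl
Why: DMF-catalysed acid chloride formation (Vilsmeier-type activation) runs cold and without strong acid or radical sources, so the isolated Z-alkene should keep its geometry.

Step 2
Reactants: 2 oleoyl chloride; 3 tris(trimethylsilyloxy)ethylene
Product: 6 (Z)-1-hydroxynonadec-10-en-2-one, via silyl keto ester 4 (not isolated), via keto acid 5 (not isolated)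
Conditions: 3 (2.2 equiv), neat, 95 °C; then dioxane–0.6 M aq HCl, 85 °C
Reagents that add atoms: tris(trimethylsilyloxy)ethylene (3), C[Si](C)(C)OC=C(O[Si](C)(C)C)O[Si](C)(C)C
Why: C-acylation of the electron-rich ketene bis(silyl) acetal by an aliphatic acid chloride, then silyl ester hydrolysis and β-keto acid decarboxylation, is an established one-flask homologation of acid chlorides to hydroxymethyl ketones, and the transient C2 stereocentre of 4 and 5 disappears with the loss of CO2.

Step 3
Reactants: 7 methyl 4,4-dimethoxybutanoate
Product: 8 4,4-dimethoxybutanal (butanedial mono(dimethyl acetal))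
Conditions: iBu2AlH (1.05 equiv), CH2Cl2, −78 °C; MeOH quench, aq potassium sodium tartrate, rt
Reagents that add atoms: none
Why: Partial ester reduction with iBu2AlH stops at the aluminium hemiacetal at −78 °C, and the non-acidic tartrate work-up releases the aldehyde without touching the dimethyl acetal.

Step 4
Reactants: 6 (Z)-1-hydroxynonadec-10-en-2-one (2 equiv, excess recovered); 8 4,4-dimethoxybutanal
Product: 11 (2R,3R,4S)-2-[(Z)-heptadec-8-enyl]-2,3,4-trihydroxycyclohexanone, via syn-aldol acetal 9 (not isolated), via keto aldehyde 10 (not isolated)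
Conditions: (2S,3R)-2-amino-3-tert-butoxybutanoic acid (O-tert-butyl-L-threonine, 20 mol %), NMP–H2O (30:1), 4 °C, 8 added by syringe pump; then TsOH·H2O (40 mol %), H2O (10 equiv), rt; then degassed THF (to 0.03 M), NaOAc (80 mol %), 2-(pentafluorophenyl)-6,7-dihydro-5H-pyrrolo[2,1-c][1,2,4]triazol-2-ium tetrafluoroborate (20 mol %), Ar, rt to 40 °C
Reagents that add atoms: water, O
Why: Proposed new method: the amino acid condenses with 6 to the Z-enamine at the hydroxylated carbon (N–H···O hydrogen bond), which attacks the only free formyl group of 8 under activation by the catalyst's carboxyl group to form C4–C5 (9); the acid switch then hydrolyses the acetal with help from the C4 hydroxyl to 10, which rests as a lactol, and the triazolylidene intercepts the open aldehyde, becomes the Breslow enaminol, adds its acyl-anion carbon C1 to the C6 ketone and is released after proton transfer. The closest known reaction types are the primary-amino-acid syn-aldol of hydroxyacetone-type ketones, the carbene-catalysed intramolecular aldehyde–ketone crossed benzoin and secondary-amine/carbene Michael–benzoin relays, whereas the aldol–benzoin pairing, the acid switch between the catalysts and a free diol resting as a lactol are untested. The one ring closes 6-exo-trig, the C6=O bond lying outside the forming carbocycle. C4 (S) and C5 (R) are set by the L-configured catalyst, the Z-enamine geometry giving the syn relation (trans on the ring) and the carboxyl-bound aldehyde being attacked on its Re face. C6 (R) is set by the substrate through a chair transition state with both hydroxyls and the C17 chain equatorial, which is also the polar Felkin–Anh arrangement (C5–O anti to the incoming C1, chain anti to C4–C5), so that the new alkoxide is axial and cis to C5–OH. The step needs reaction at a single formyl group, enamine formation towards CH2OH and not C1', and acyl-anion attack on the ketone and not on another aldehyde, which are secured in turn by the acetal (it also keeps the 1,4-dialdehyde away from the primary amine and so prevents Paal–Knorr pyrrole formation), by the hydroxyl-stabilised enamine, and by the α-oxygen-activated ketone placed for six-ring closure while dilution and the lactol keep free aldehyde scarce.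

Step 5
Reactants: 11 (2R,3R,4S)-2-[(Z)-heptadec-8-enyl]-2,3,4-trihydroxycyclohexanone
Product: 12 (4S,5R,6R)-6-[(Z)-heptadec-8-enyl]-1,4,5,6-tetrakis(trimethylsilyloxy)cyclohex-1-ene (target numbering)
Conditions: TMSOTf (6 equiv), Et3N (10 equiv), CH2Cl2, 0 °C to rt; cold aq NaHCO3, pentane; used crude
Reagents that add atoms: trimethylsilyl trifluoromethanesulfonate, C[Si](C)(C)OS(=O)(=O)C(F)(F)F
Why: Soft enolisation and O-silylation cap the three hydroxyls (which blocks α-ketol rearrangement) and give a single silyl enol ether, because only C2 carries α-hydrogens while C6 is quaternary, and no stereocentre is touched.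

Step 6
Reactants: 12 tetrakis(trimethylsilyl) enol ether
Product: 13 (4S,5R,6R)-6-[(Z)-heptadec-8-enyl]-4,5,6-tris(trimethylsilyloxy)cyclohex-2-en-1-one
Conditions: Pd(OAc)2 (1.1 equiv), MeCN–CH2Cl2 (3:1), rt; filtration through Florisil
Reagents that add atoms: none
Why: In the Saegusa–Ito oxidation divalent palladium replaces silicon to give the C2-palladated ketone, syn β-hydride elimination of a C3 hydrogen installs C2=C3 with release of zerovalent palladium, and the neutral room-temperature medium should spare the remote Z-alkene and the three stereocentres.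

Step 7
Reactants: 13 tris(trimethylsilyl) enone
Product: 14 pleiogenone A, (4S,5R,6R)-6-[(Z)-heptadec-8-enyl]-4,5,6-trihydroxycyclohex-2-en-1-one
Conditions: 1 M aq HCl–THF (1:10), 0 °C to rt
Reagents that add atoms: none
Why: Acid-catalysed hydrolysis of trimethylsilyl ethers is fast even at the tertiary C6 oxygen, and an acidic medium avoids the α-ketol rearrangement, oxa-Michael addition and epimerisation that base could cause in the γ-hydroxy enone, so 4S,5R,6R is retained.

Compound list
1 | oleic acid, (Z)-octadec-9-enoic acid | CCCCCCCC/C=C\CCCCCCCC(=O)O | starting material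
2 | oleoyl chloride, (Z)-octadec-9-enoyl chloride | CCCCCCCC/C=C\CCCCCCCC(=O)Cl | intermediate
3 | tris(trimethylsilyloxy)ethylene | C[Si](C)(C)OC=C(O[Si](C)(C)C)O[Si](C)(C)C | starting material
4 | trimethylsilyl (Z)-3-oxo-2-(trimethylsilyloxy)icos-11-enoate (racemic at C2, not isolated) | CCCCCCCC/C=C\CCCCCCCC(=O)C(O[Si](C)(C)C)C(=O)O[Si](C)(C)C | intermediate
5 | (Z)-2-hydroxy-3-oxoicos-11-enoic acid (racemic at C2, not isolated) | CCCCCCCC/C=C\CCCCCCCC(=O)C(O)C(=O)O | intermediate
6 | (Z)-1-hydroxynonadec-10-en-2-one | CCCCCCCC/C=C\CCCCCCCC(=O)CO | intermediate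
7 | methyl 4,4-dimethoxybutanoate | COC(=O)CCC(OC)OC | starting material
8 | 4,4-dimethoxybutanal | O=CCCC(OC)OC | intermediate
9 | (4S,5R,14Z)-4,5-dihydroxy-1,1-dimethoxytricos-14-en-6-one (syn diol, not isolated) | CCCCCCCC/C=C\CCCCCCCC(=O)[C@H](O)[C@@H](O)CCC(OC)OC | intermediate
10 | (4S,5R,14Z)-4,5-dihydroxy-6-oxotricos-14-enal (open form, rests as its lactol, not isolated) | CCCCCCCC/C=C\CCCCCCCC(=O)[C@H](O)[C@@H](O)CCC=O | intermediate
11 | (2R,3R,4S)-2-[(Z)-heptadec-8-enyl]-2,3,4-trihydroxycyclohexanone | CCCCCCCC/C=C\CCCCCCC[C@]1(O)C(=O)CC[C@H](O)[C@H]1O | intermediate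
12 | (4S,5R,6R)-6-[(Z)-heptadec-8-enyl]-1,4,5,6-tetrakis(trimethylsilyloxy)cyclohex-1-ene | CCCCCCCC/C=C\CCCCCCC[C@]1(O[Si](C)(C)C)C(O[Si](C)(C)C)=CC[C@H](O[Si](C)(C)C)[C@H]1O[Si](C)(C)C | intermediate
13 | (4S,5R,6R)-6-[(Z)-heptadec-8-enyl]-4,5,6-tris(trimethylsilyloxy)cyclohex-2-en-1-one | CCCCCCCC/C=C\CCCCCCC[C@]1(O[Si](C)(C)C)C(=O)C=C[C@H](O[Si](C)(C)C)[C@H]1O[Si](C)(C)C | intermediate
14 | pleiogenone A, (4S,5R,6R)-6-[(Z)-heptadec-8-enyl]-4,5,6-trihydroxycyclohex-2-en-1-one | CCCCCCCC/C=C\CCCCCCC[C@]1(O)C(=O)C=C[C@H](O)[C@H]1O | target

Total step count: 7. Longest linear sequence: 6 (steps 1, 2, 4, 5, 6, 7). Step 3 is a one-step side branch.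

Steps most likely to fail

1. Step 4. Several processes could undermine the relay.
- Self-condensation of the unbranched aldehyde may outrun the cross-aldol.
- The enamine may form towards C1'.
- The syn relation may erode by retro-aldol once the medium is buffered.
- Amine, acid and carbene may interfere with one another.
- Traces of air may oxidise the enaminol.
- Facial selectivity at C6 may be poor.

The fallback sets out from 6 and 8 and returns at 11. It takes the relay apart into isolated, protected stages, each of a known type.
- The amino-acid aldol is stopped after its first stage, and 9 is isolated and freed from its anti isomer by chromatography.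
- 2,2-Dimethoxypropane and pyridinium p-toluenesulfonate convert the diol into the trans-dioxolane (4S,5R,14Z)-1,1-dimethoxy-4,5-(isopropylidenedioxy)tricos-14-en-6-one F1.
- Pyridinium p-toluenesulfonate in wet acetone exchanges only the acyclic dimethyl acetal, the solvent holding the acetonide in place. This gives (4S,5R,14Z)-4,5-(isopropylidenedioxy)-6-oxotricos-14-enal F2, which cannot hide as a lactol.
- The established intramolecular aldehyde–ketone benzoin, with 3-benzyl-5-(2-hydroxyethyl)-4-methylthiazolium chloride and Et3N in THF, closes F2 to the trans-fused (2R,3R,4S)-2-[(Z)-heptadec-8-enyl]-2-hydroxy-3,4-(isopropylidenedioxy)cyclohexanone F3. The rigid dioxolane holds both ring oxygens equatorial.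
- If a stronger facial bias at C6 is wanted, either enantiomer of 2-(pentafluorophenyl)-5a,10b-dihydro-4H,6H-indeno[2,1-b][1,2,4]triazolo[4,3-d][1,4]oxazin-2-ium tetrafluoroborate can replace the thiazolium salt.
- Aqueous acetic acid at 40 °C removes the strained acetonide and gives 11.

2. Step 6. Divalent palladium, or the palladium hydride formed on elimination, may isomerise or migrate the Z-alkene of the chain. The acetic acid released may also protodesilylate the enol ether back to the saturated ketone.

The fallback sets out from 12 and returns at 13. It replaces the metal-mediated dehydrogenation by α-selenenylation and selenoxide elimination.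
- PhSeCl (1.0 equiv) in CH2Cl2 at −78 °C should react with the silyl enol ether far faster than with the unactivated alkene. This gives (4S,5R,6R)-6-[(Z)-heptadec-8-enyl]-2-(phenylselanyl)-4,5,6-tris(trimethylsilyloxy)cyclohexanone F4 as C2 epimers, both of which have a syn C3 hydrogen.
- mCPBA (1.0 equiv) at −78 °C gives the corresponding 2-(phenylseleninyl) ketone F5.
- Warming F5 with iPr2NH induces syn elimination to 13.

3. Step 5. Silylation of the hindered tertiary carbinol at C6 may be incomplete. Lewis-acid-induced α-ketol rearrangement may occur before that hydroxyl is capped. The labile trimethylsilyl groups or the enol ether may also be lost during work-up.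

The fallback sets out from 11 and returns at 14. It avoids both the silyl enol ether and palladium.
- TESOTf and 2,6-lutidine in CH2Cl2 give the chromatographically stable (2R,3R,4S)-2-[(Z)-heptadec-8-enyl]-2,3,4-tris(triethylsilyloxy)cyclohexanone F6.
- Hard enolisation with LiN(SiMe3)2 in THF at −78 °C, followed by N-tert-butylbenzenesulfinimidoyl chloride (Mukaiyama dehydrogenation), gives (4S,5R,6R)-6-[(Z)-heptadec-8-enyl]-4,5,6-tris(triethylsilyloxy)cyclohex-2-en-1-one F7 directly.
- HF·pyridine in THF at 0 °C then gives 14.

Further compounds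
F1 | step 4 | (4S,5R,14Z)-1,1-dimethoxy-4,5-(isopropylidenedioxy)tricos-14-en-6-one | CCCCCCCC/C=C\CCCCCCCC(=O)[C@@H]1OC(C)(C)O[C@H]1CCC(OC)OC
F2 | step 4 | (4S,5R,14Z)-4,5-(isopropylidenedioxy)-6-oxotricos-14-enal | CCCCCCCC/C=C\CCCCCCCC(=O)[C@@H]1OC(C)(C)O[C@H]1CCC=O
F3 | step 4 | (2R,3R,4S)-2-[(Z)-heptadec-8-enyl]-2-hydroxy-3,4-(isopropylidenedioxy)cyclohexanone | CCCCCCCC/C=C\CCCCCCC[C@]1(O)C(=O)CC[C@@H]2OC(C)(C)O[C@@H]12
F4 | step 6 | (4S,5R,6R)-6-[(Z)-heptadec-8-enyl]-2-(phenylselanyl)-4,5,6-tris(trimethylsilyloxy)cyclohexanone (C2 epimers) | CCCCCCCC/C=C\CCCCCCC[C@]1(O[Si](C)(C)C)C(=O)C([Se]c2ccccc2)C[C@H](O[Si](C)(C)C)[C@H]1O[Si](C)(C)C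
F5 | step 6 | (4S,5R,6R)-6-[(Z)-heptadec-8-enyl]-2-(phenylseleninyl)-4,5,6-tris(trimethylsilyloxy)cyclohexanone (epimers at C2 and Se) | CCCCCCCC/C=C\CCCCCCC[C@]1(O[Si](C)(C)C)C(=O)C([Se](=O)c2ccccc2)C[C@H](O[Si](C)(C)C)[C@H]1O[Si](C)(C)C
F6 | step 5 | (2R,3R,4S)-2-[(Z)-heptadec-8-enyl]-2,3,4-tris(triethylsilyloxy)cyclohexanone | CCCCCCCC/C=C\CCCCCCC[C@]1(O[Si](CC)(CC)CC)C(=O)CC[C@H](O[Si](CC)(CC)CC)[C@H]1O[Si](CC)(CC)CC
F7 | step 5 | (4S,5R,6R)-6-[(Z)-heptadec-8-enyl]-4,5,6-tris(triethylsilyloxy)cyclohex-2-en-1-one | CCCCCCCC/C=C\CCCCCCC[C@]1(O[Si](CC)(CC)CC)C(=O)C=C[C@H](O[Si](CC)(CC)CC)[C@H]1O[Si](CC)(CC)CC
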